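**Plan**

- **Numbering and cuts.** Lignan numbering is used: C7–C8–C9 is the carbinol half and C7'–C8'–C9' the benzyl half. The target is 7S,8R,8'R, trans on the ring. The retrosynthesis cuts C1–C7 (syringyl–carbinol bond) first, then C1'–C7' (syringyl–CH2 bond), then C8–C7'/C8–C8' of a cyclopropane-fused lactone. That lactone comes from di-tert-butyl malonate (C7, C8, C9) and (R)-epichlorohydrin (C7', C8', C9'). Both syringyl rings come from one aryl bromide.
- **Forward order.** Cyclopropane γ-lactone, then opening by the aryl copper reagent (benzyl arm), then CO2tBu to C7H2OH, then lactone C9=O to CH2 (the old lactone ring becomes the tetrahydrofuran ring), then the O7-carbamate, then union with the aryl boronic ester, then desilylation.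
- **Enabling feature.** C7 is an oxygen-bearing carbon outside the tetrahydrofuran ring, bonded to C8 and to C1 of an electron-rich syringyl ring. Without the aryl group it is a primary CH2–O7, and a chiral diamine–alkyllithium complex can tell its two hydrogens apart once O7 carries a carbamoyl group. The ring oxygen is γ to C7, so no β-elimination is possible. The same carbamate leaves when the aryl group shifts from boron to C7.
- **Stereochemistry.** C8' comes from (R)-epichlorohydrin (one inversion on cyclopropane closure). C8 comes from thermodynamic trans protonation of a malonate-type enolate. C7 is set by reagent control with (+)-sparteine (retention, inversion, retention).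

Key step: step 10

Remark: Ar = 3,5-dimethoxy-4-(triisopropylsilyloxy)phenyl and Cb = N,N-diisopropylcarbamoyl. It is assumed that the trans isomer of the α-carboxy-β-benzyl lactone is clearly favoured at equilibrium, as is usual for 3,4-disubstituted γ-lactones.

**Step 1**
Reactants: 1 4-bromo-2,6-dimethoxyphenol
Product: 2 (4-bromo-2,6-dimethoxyphenoxy)triisopropylsilane (ArBr)
Conditions: TIPSCl, imidazole, DMF, rt to 40 °C
Reagents that add atoms: chlorotriisopropylsilane, CC(C)[Si](Cl)(C(C)C)C(C)C
Why: Silyl ether protection of the phenol; the TIPS group has no acidic C–H, should withstand Grignard, organolithium, hydride, TFA and BF3 steps, and leaves with buffered fluoride under conditions that spare a p-hydroxybenzylic alcohol.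

**Step 2**
Reactants: 2 ArBr
Product: 4 2-[3,5-dimethoxy-4-(triisopropylsilyloxy)phenyl]-4,4,5,5-tetramethyl-1,3,2-dioxaborolane (ArBpin), via aryllithium 3 (not isolated)
Conditions: n-BuLi, THF, −78 °C; i-PrOBpin, −78 °C to rt
Reagents that add atoms: 2-isopropoxy-4,4,5,5-tetramethyl-1,3,2-dioxaborolane, CC(C)OB1OC(C)(C)C(C)(C)O1
Why: Bromine–lithium exchange followed by electrophilic borylation places boron regiospecifically on the former C–Br carbon.

**Step 3**
Reactants: 5 di-tert-butyl malonate; 6 (R)-epichlorohydrin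
Product: 7 tert-butyl (1R,5R)-2-oxo-3-oxabicyclo[3.1.0]hexane-1-carboxylate (cis-fused cyclopropane lactone)
Conditions: t-BuOK, t-BuOH, rt to reflux
Reagents that add atoms: none
Why: Tandem malonate alkylation–cyclopropanation–lactonisation, in which the malonate anion opens the epoxide at CH2, the alkoxide re-closes an epoxide with loss of chloride, the second malonate carbanion opens it 3-exo-tet with inversion at the stereocentre and the cis CH2O− lactonises, so that C8' is taken from the chiral pool.

**Step 4**
Reactants: 2 ArBr; 7 cyclopropane lactone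
Product: 9 tert-butyl (3R,4R)-4-(ArCH2)-2-oxotetrahydrofuran-3-carboxylate (trans), via arylmagnesium bromide 8 (not isolated)
Conditions: Mg, THF, 40 °C; CuI (20 mol%), THF, −40 °C; 7, −40 to 0 °C; aq. NH4Cl
Reagents that add atoms: none
Why: Copper-catalysed homoconjugate addition of an aryl Grignard reagent to a doubly activated cyclopropane, in which attack at the unhindered cyclopropane CH2 breaks the bond to the quaternary carbon without touching C8', and the acidic malonate-type C8–H should equilibrate so that the bulky ester ends trans to the benzyl group (C8 set by thermodynamic control).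

**Step 5**
Reactants: 9 tert-butyl ester lactone
Product: 10 (3S,4R)-4-(ArCH2)-2-oxotetrahydrofuran-3-carboxylic acid (trans)
Conditions: TFA, CH2Cl2, 0 °C to rt; evaporation below 30 °C
Reagents that add atoms: none
Why: Acidolysis of a tert-butyl ester (loss of isobutene) frees the acid without base or heat, so the lactone and the aryl silyl ether should survive, decarboxylation is avoided and C8 stays trans.

**Step 6**
Reactants: 10 lactone acid
Product: 11 (3S,4R)-3-(hydroxymethyl)-4-(ArCH2)dihydrofuran-2(3H)-one (trans)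
Conditions: BH3·SMe2, THF, 0 °C to rt; MeOH
Reagents that add atoms: none
Why: Chemoselective borane reduction of a carboxylic acid (via the acyloxyborane) in the presence of a lactone turns the malonate-derived carboxyl carbon into C7H2OH with C8 and C8' untouched, and any minor cis isomer can be removed here by chromatography.

**Step 7**
Reactants: 11 hydroxymethyl lactone
Product: 12 (3S,4R)-3-(hydroxymethyl)-4-(ArCH2)tetrahydrofuran-2-ol (lactol, both anomers)
Conditions: DIBAL-H (2.2 equiv), CH2Cl2, −78 °C; Rochelle salt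
Reagents that add atoms: none
Why: Partial reduction of a γ-lactone with DIBAL-H stops at the stable aluminium hemiacetal at low temperature and gives the lactol on work-up, with the first equivalent consumed by the free OH.

**Step 8**
Reactants: 12 lactol
Product: 13 [(3S,4R)-4-(ArCH2)tetrahydrofuran-3-yl]methanol (trans)
Conditions: Et3SiH, BF3·OEt2, CH2Cl2, −78 to −30 °C
Reagents that add atoms: none
Why: Ionic reduction of a lactol, in which BF3 ionises the anomeric OH and excess silane traps the oxocarbenium ion, a standard way from dibenzylbutyrolactols to 9,9'-epoxylignans that touches no stereocentre.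

**Step 9**
Reactants: 13 tetrahydrofuran alcohol
Product: 14 [(3R,4R)-4-(ArCH2)tetrahydrofuran-3-yl]methyl N,N-diisopropylcarbamate
Conditions: i-Pr2NCOCl, Et3N, DMAP (cat.), toluene, 80 °C
Reagents that add atoms: N,N-diisopropylcarbamoyl chloride, CC(C)N(C(C)C)C(=O)Cl
Why: O-carbamoylation of a primary alcohol installs the group that later directs the lithiation at C7 and then acts as the leaving group.

**Step 10**
Reactants: 14 carbamate; 4 ArBpin
Product: 18 (S)-Ar[(3R,4R)-4-(ArCH2)tetrahydrofuran-3-yl]methanol, via lithiated carbamate 15 (not isolated), via lithium boronate complex 16 (not isolated), via benzylic boronic ester 17 (not isolated)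
Conditions: s-BuLi, (+)-sparteine, Et2O, −78 °C; 4, −78 °C; MgBr2·OEt2, −78 °C to reflux; then NaBO3·4H2O, THF/H2O, rt
Reagents that add atoms: sodium perborate, [Na+].[O-]OB=O
Why: s-BuLi·(+)-sparteine, held by the carbamoyl C=O, removes the pro-R hydrogen at C7 to give the configurationally stable (R)-α-oxyorganolithium 15, which adds to boronic ester 4 with retention to give boronate 16; on warming with MgBr2 the syringyl group shifts from boron to C7 antiperiplanar to the departing carbamate (inversion), which forms the C1–C7 bond, and perborate then replaces boron by OH with retention. The closest known reaction type is the sparteine-mediated lithiation–borylation of primary O-alkyl carbamates with aryl pinacol boronic esters, a reagent-controlled Matteson-type 1,2-metalate rearrangement followed by oxidation. No ring is closed. The one new stereocentre, C7, should be fixed as S by the chiral diamine and the stereospecific retention–inversion–retention sequence rather than by the weak facial bias of the neighbouring C8 centre, and because C7 never reaches the aldehyde level no epimerisable C8–H next to a carbonyl group arises. The step needs site selectivity for C7–H over the ArCH2, aryl C–H (ortho to OMe) and ring OCH2 positions, which the directing carbamate secures at −78 °C in Et2O, and it needs a carbanion without a β-leaving group, which holds because the ring oxygen is γ to C7. In one flask the step joins the two halves, sets the last stereocentre and installs the hydroxyl group.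

**Step 11**
Reactants: 18 bis-TIPS ether
Product: 19 (S)-(4-hydroxy-3,5-dimethoxyphenyl)[(3R,4R)-4-(4-hydroxy-3,5-dimethoxybenzyl)tetrahydrofuran-3-yl]methanol (target)
Conditions: TBAF, AcOH, THF, 0 °C
Reagents that add atoms: none
Why: Fluoride-mediated cleavage of both aryl silyl ethers, buffered with acetic acid so that neither acid ionisation nor phenoxide-driven quinone methide formation at C7 should erode the benzylic stereocentre.

**Compound list**

| No. | Name | SMILES | Role |
|---|---|---|---|
| 1 | 4-bromo-2,6-dimethoxyphenol | COc1cc(Br)cc(OC)c1O | starting material |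
| 2 | (4-bromo-2,6-dimethoxyphenoxy)triisopropylsilane | COc1cc(Br)cc(OC)c1O[Si](C(C)C)(C(C)C)C(C)C | intermediate |
| 3 | [3,5-dimethoxy-4-(triisopropylsilyloxy)phenyl]lithium | COc1cc([Li])cc(OC)c1O[Si](C(C)C)(C(C)C)C(C)C | intermediate |
| 4 | ArBpin | COc1cc(B2OC(C)(C)C(C)(C)O2)cc(OC)c1O[Si](C(C)C)(C(C)C)C(C)C | intermediate |
| 5 | di-tert-butyl malonate | CC(C)(C)OC(=O)CC(=O)OC(C)(C)C | starting material |
| 6 | (R)-epichlorohydrin | ClC[C@H]1CO1 | starting material |
| 7 | tert-butyl (1R,5R)-2-oxo-3-oxabicyclo[3.1.0]hexane-1-carboxylate | O=C1OC[C@@H]2C[C@]12C(=O)OC(C)(C)C | intermediate |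
| 8 | [3,5-dimethoxy-4-(triisopropylsilyloxy)phenyl]magnesium bromide | COc1cc([Mg]Br)cc(OC)c1O[Si](C(C)C)(C(C)C)C(C)C | intermediate |
| 9 | tert-butyl (3R,4R)-4-(ArCH2)-2-oxotetrahydrofuran-3-carboxylate | COc1cc(C[C@H]2COC(=O)[C@@H]2C(=O)OC(C)(C)C)cc(OC)c1O[Si](C(C)C)(C(C)C)C(C)C | intermediate |
| 10 | (3S,4R)-4-(ArCH2)-2-oxotetrahydrofuran-3-carboxylic acid | COc1cc(C[C@H]2COC(=O)[C@@H]2C(=O)O)cc(OC)c1O[Si](C(C)C)(C(C)C)C(C)C | intermediate |
| 11 | (3S,4R)-3-(hydroxymethyl)-4-(ArCH2)dihydrofuran-2(3H)-one | COc1cc(C[C@H]2COC(=O)[C@@H]2CO)cc(OC)c1O[Si](C(C)C)(C(C)C)C(C)C | intermediate |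
| 12 | (3S,4R)-3-(hydroxymethyl)-4-(ArCH2)tetrahydrofuran-2-ol (anomers) | COc1cc(C[C@H]2COC(O)[C@@H]2CO)cc(OC)c1O[Si](C(C)C)(C(C)C)C(C)C | intermediate |
| 13 | [(3S,4R)-4-(ArCH2)tetrahydrofuran-3-yl]methanol | COc1cc(C[C@H]2COC[C@@H]2CO)cc(OC)c1O[Si](C(C)C)(C(C)C)C(C)C | intermediate |
| 14 | [(3R,4R)-4-(ArCH2)tetrahydrofuran-3-yl]methyl N,N-diisopropylcarbamate | COc1cc(C[C@H]2COC[C@@H]2COC(=O)N(C(C)C)C(C)C)cc(OC)c1O[Si](C(C)C)(C(C)C)C(C)C | intermediate |
| 15 | (R)-C7-lithiated carbamate | COc1cc(C[C@H]2COC[C@@H]2[C@H](OC(=O)N(C(C)C)C(C)C)[Li])cc(OC)c1O[Si](C(C)C)(C(C)C)C(C)C | intermediate |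
| 16 | lithium boronate complex (C7 bears OCb and the aryl pinacol borate) | [Li+].COc1cc(C[C@H]2COC[C@@H]2[C@H](OC(=O)N(C(C)C)C(C)C)[B-]3(OC(C)(C)C(C)(C)O3)c3cc(OC)c(O[Si](C(C)C)(C(C)C)C(C)C)c(OC)c3)cc(OC)c1O[Si](C(C)C)(C(C)C)C(C)C | intermediate |
| 17 | (7S)-benzylic pinacol boronic ester | COc1cc(C[C@H]2COC[C@@H]2[C@H](B3OC(C)(C)C(C)(C)O3)c3cc(OC)c(O[Si](C(C)C)(C(C)C)C(C)C)c(OC)c3)cc(OC)c1O[Si](C(C)C)(C(C)C)C(C)C | intermediate |
| 18 | (S)-Ar[(3R,4R)-4-(ArCH2)tetrahydrofuran-3-yl]methanol | COc1cc(C[C@H]2COC[C@@H]2[C@H](O)c3cc(OC)c(O[Si](C(C)C)(C(C)C)C(C)C)c(OC)c3)cc(OC)c1O[Si](C(C)C)(C(C)C)C(C)C | intermediate |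
| 19 | (7S,8R,8'R)-4,4',7-trihydroxy-3,3',5,5'-tetramethoxy-9,9'-epoxylignan | COc1cc(C[C@H]2COC[C@@H]2[C@H](O)c2cc(OC)c(O)c(OC)c2)cc(OC)c1O | target |

**Step count**

Total step count: 11.
Longest linear sequence: 9 (steps 1, 4, 5, 6, 7, 8, 9, 10, 11).

**Steps most likely to fail**

**Step 10.**
- Risk: deprotonation next to the branched C8 centre may be slow or mismatched with the diamine. Ring lithiation may compete. The 1,2-shift may be reluctant, with loss of conversion or of facial fidelity at C7.
- Fallback (from 13, back at 18):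
  - 13 is oxidised with Dess–Martin periodinane to the trans aldehyde (3R,4R)-4-(ArCH2)tetrahydrofuran-3-carbaldehyde F1.
  - Aryllithium 3 (from 2 as in step 2) is added at −78 °C to give the C7-epimeric carbinols F2.
  - Both epimers are oxidised together to the aryl ketone F3.
  - A Corey–Bakshi–Shibata reduction with the oxazaborolidine (its enantiomer chosen for 7S) and BH3·SMe2 sets C7 by catalyst-controlled hydride delivery and gives 18.

**Step 4.**
- Risk: the aryl metal may attack the lactone or ester carbonyl instead of the ring. The less nucleophilic aryl copper species may open the cyclopropane only sluggishly.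
- Fallback (from 2, back at 11):
  - A Heck reaction of 2 with commercial 4-methyl hydrogen itaconate (Pd(OAc)2, P(o-tol)3, Et3N) gives (E)-2-(Ar-methylidene)succinic acid 4-methyl ester F4.
  - Rhodium-catalysed asymmetric hydrogenation with a DuPhos-type bisphosphine (the ligand antipode that leads to the R acid) gives (R)-2-(ArCH2)succinic acid 4-methyl ester F5.
  - Borane reduction of the free acid with acid-promoted lactonisation gives (R)-4-(ArCH2)dihydrofuran-2(3H)-one F6.
  - The lithium enolate of F6 (LDA, −78 °C) is hydroxymethylated with monomeric formaldehyde anti to the benzyl group to give 11.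

**Step 8.**
- Risk: the electron-rich aryl ring may intercept the oxocarbenium ion (Friedel–Crafts closure). C8 may also epimerise through the open hydroxy-aldehyde form of the lactol.
- Fallback (from 11, back at 14):
  - 11 is O-carbamoylated (i-Pr2NCOCl, pyridine) to the lactone carbamate F7.
  - LiBH4 opens the lactone to the 1,4-diol carbamate F8.
  - A Mitsunobu cyclodehydration (PPh3, DIAD) closes the tetrahydrofuran ring by 5-exo-tet etherification at a primary carbon, which gives 14 without any cationic intermediate.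

**Further compounds**

F1 | step 10 | (3R,4R)-4-(ArCH2)tetrahydrofuran-3-carbaldehyde | COc1cc(C[C@H]2COC[C@@H]2C=O)cc(OC)c1O[Si](C(C)C)(C(C)C)C(C)C
F2 | step 10 | Ar[(3R,4R)-4-(ArCH2)tetrahydrofuran-3-yl]methanol, both C7 epimers | COc1cc(C[C@H]2COC[C@@H]2C(O)c3cc(OC)c(O[Si](C(C)C)(C(C)C)C(C)C)c(OC)c3)cc(OC)c1O[Si](C(C)C)(C(C)C)C(C)C
F3 | step 10 | Ar [(3R,4R)-4-(ArCH2)tetrahydrofuran-3-yl] ketone | COc1cc(C[C@H]2COC[C@@H]2C(=O)c3cc(OC)c(O[Si](C(C)C)(C(C)C)C(C)C)c(OC)c3)cc(OC)c1O[Si](C(C)C)(C(C)C)C(C)C
F4 | step 4 | (E)-2-(Ar-methylidene)succinic acid 4-methyl ester | OC(=O)/C(CC(=O)OC)=C/c1cc(OC)c(O[Si](C(C)C)(C(C)C)C(C)C)c(OC)c1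
F5 | step 4 | (R)-2-(ArCH2)succinic acid 4-methyl ester | COC(=O)C[C@@H](Cc1cc(OC)c(O[Si](C(C)C)(C(C)C)C(C)C)c(OC)c1)C(=O)O
F6 | step 4 | (R)-4-(ArCH2)dihydrofuran-2(3H)-one | COc1cc(C[C@H]2COC(=O)C2)cc(OC)c1O[Si](C(C)C)(C(C)C)C(C)C
F7 | step 8 | [(3S,4R)-4-(ArCH2)-2-oxotetrahydrofuran-3-yl]methyl N,N-diisopropylcarbamate | COc1cc(C[C@H]2COC(=O)[C@@H]2COC(=O)N(C(C)C)C(C)C)cc(OC)c1O[Si](C(C)C)(C(C)C)C(C)C
F8 | step 8 | (2R,3R)-4-hydroxy-2-(hydroxymethyl)-3-(ArCH2)butyl N,N-diisopropylcarbamate | COc1cc(C[C@@H](CO)[C@H](CO)COC(=O)N(C(C)C)C(C)C)cc(OC)c1O[Si](C(C)C)(C(C)C)C(C)C
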